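Everything rests on cutting the C4a–C5 bond of ring A. The oxygens on C5, C7 and C8a mark a poly-β-carbonyl chain. C5 is read as an ester carbon, C7 as a methyl enol ether, and C8a as the O1-bearing carbon of an enantiopure 2,3-dihydropyran-4-one (ring C). One base-induced Claisen closure, C4a onto C5 with loss of methanol and enolisation, builds the whole aromatic ring. It releases only the chelated 5-OH, keeps O7 methylated, and locks the benzyl group at C6 because O1 already sits on C8a. The precursor is the (2R)-2-aryl-dihydropyranone bearing a CH2–C(OMe)=C(CH2Ar)–CO2Me arm on C8a, assembled without any base touching C3–H.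

Key step: step 7

Assumption: flavanone numbering (O1, C2, C3, C4, C4a, C5 to C8, C8a) is used for all intermediates, and (R)-BINOL is taken to open the Re face of 1 as in related titanium–BINOL additions to aryl aldehydes; should the sense be opposite, (S)-BINOL is used.

Step 1
Reactants: 1 4-(benzyloxy)benzaldehyde; 2 (E)-1-methoxy-3-(trimethylsilyloxy)buta-1,3-diene
Product: 4 (2R)-2-[4-(benzyloxy)phenyl]-2,3-dihydro-4H-pyran-4-one, via silylated aldol adduct 3 (not isolated)
Conditions: Ti(OiPr)4 (10 mol %), (R)-BINOL (20 mol %), 4 Å MS, Et2O, −20 °C; then cat. CF3CO2H, CH2Cl2, 0 °C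
Reagents that add atoms: none
Why: Catalytic enantioselective hetero-Diels–Alder reaction that runs through a Mukaiyama aldol addition: the titanium–BINOL complex binds the aldehyde and leaves its Re face open to the diene terminus, which sets C2 as R, and acid then closes ring C by conjugate addition of the oxygen and loss of the methoxy group without touching C2.

Step 2
Reactants: 5 methyl acetoacetate; 6 2-(benzyloxy)benzyl bromide
Product: 7 methyl 2-[2-(benzyloxy)benzyl]-3-oxobutanoate
Conditions: NaH, THF, 0 °C to rt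
Reagents that add atoms: none
Why: Acetoacetic ester alkylation, an SN2 reaction of a soft sodium enolate with a reactive benzylic bromide in which a slight excess of 5 holds back double alkylation, and the stereocentre formed is of no account because it becomes sp2 in step 3.

Step 3
Reactants: 7 methyl 2-[2-(benzyloxy)benzyl]-3-oxobutanoate
Product: 8 methyl (E)-2-[2-(benzyloxy)benzyl]-3-methoxybut-2-enoate
Conditions: HC(OMe)3, cat. H2SO4, MeOH, 50 °C; then cat. TsOH, toluene, reflux with removal of MeOH
Reagents that add atoms: trimethyl orthoformate, COC(OC)OC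
Why: Acid-catalysed ketalisation by the orthoester followed by loss of methanol (enol ether formation from a β-keto ester) is pulled by conjugation with the ester toward the E isomer, and any Z isomer gives the same dienolate in step 4.

Step 4
Reactants: 8 methyl (E)-2-[2-(benzyloxy)benzyl]-3-methoxybut-2-enoate
Product: 9 2-[2-(benzyloxy)benzyl]-1,3-dimethoxy-1-(triethylsilyloxy)buta-1,3-diene
Conditions: LiN(iPr)2, THF, −78 °C; Et3SiCl, −78 to 0 °C; LiCl filtered off, used crude
Reagents that add atoms: chlorotriethylsilane, CC[Si](Cl)(CC)CC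
Why: γ-Deprotonation of the β-methoxy enoate gives the lithium dienolate, whose O-silylation furnishes the vinylogous silyl ketene acetal, the standard way to 1,3-dialkoxy-1-silyloxybutadienes, while the benzyl ethers are inert to the amide base at this temperature.

Step 5
Reactants: 4 (2R)-2-[4-(benzyloxy)phenyl]-2,3-dihydro-4H-pyran-4-one; 9 2-[2-(benzyloxy)benzyl]-1,3-dimethoxy-1-(triethylsilyloxy)buta-1,3-diene
Product: 10 methyl (E)-2-[2-(benzyloxy)benzyl]-4-{(2S,6R)-6-[4-(benzyloxy)phenyl]-4-(triethylsilyloxy)-5,6-dihydro-2H-pyran-2-yl}-3-methoxybut-2-enoate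
Conditions: Et3SiOTf (20 mol %), CH2Cl2, −78 °C; Et3N quench, aq NaHCO3
Reagents that add atoms: none
Why: Vinylogous Mukaiyama–Michael addition in which silylation of the C4 carbonyl turns 4 into an oxocarbenium ion that the free terminal CH2 of 9 attacks at C8a (the α-carbon is blocked by the benzyl group), silyl transfer fixes the enol regiospecifically between C4 and C4a, axial attack anti to the C2 aryl group should give the 2,6-trans ring whose C8a centre is erased in step 6, and no base ever meets C3–H.

Step 6
Reactants: 10 methyl (E)-2-[2-(benzyloxy)benzyl]-4-{(2S,6R)-6-[4-(benzyloxy)phenyl]-4-(triethylsilyloxy)-5,6-dihydro-2H-pyran-2-yl}-3-methoxybut-2-enoate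
Product: 11 methyl (E)-2-[2-(benzyloxy)benzyl]-4-{(2R)-2-[4-(benzyloxy)phenyl]-4-oxo-3,4-dihydro-2H-pyran-6-yl}-3-methoxybut-2-enoate
Conditions: Pd(OAc)2 (1.1 equiv), MeCN, rt
Reagents that add atoms: none
Why: Saegusa–Ito oxidation, in which divalent palladium binds at C4a only where the silyl enol ether sits and β-hydride elimination of C8a–H restores the vinylogous ester, so that the double bond cannot stray toward C3 and C2 and the stereocentre stays intact under neutral conditions.

Step 7
Reactants: 11 methyl (E)-2-[2-(benzyloxy)benzyl]-4-{(2R)-2-[4-(benzyloxy)phenyl]-4-oxo-3,4-dihydro-2H-pyran-6-yl}-3-methoxybut-2-enoate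
Product: 14 (2R)-2-[4-(benzyloxy)phenyl]-6-[2-(benzyloxy)benzyl]-5-hydroxy-7-methoxychroman-4-one, via lithium trienolate 12 (not isolated), via cyclohexadienone 13 (not isolated)
Conditions: LiN(SiMe3)2 (1.1 equiv), THF (0.01 M), −78 to 0 °C; AcOH, −78 °C
Reagents that add atoms: none
Why: Proposed new method: the amide base removes a C8 proton, which is activated through conjugation by both the C4 ketone and the C5 ester and is far more acidic than C3–H, giving the planar anion 12 with charge spread over O4, C4a, C8, C6 and the ester oxygen; the weakened C6–C7 and C8–C8a bonds rotate, so C5 can reach C4a whatever the enol ether geometry. C4a then adds to the ester carbonyl with lithium bridging O4 and the ester oxygen (equally describable as a 6π closure of the C4a=C8a–C8=C7–C6=C5 trienolate), methoxide leaves, and dienone 13 is deprotonated at once to the phenoxide, so aromatisation makes the closure irreversible. The nearest known reaction type is the classical alkoxide-induced folding of 3,5,7-trioxo esters or their partial enol ethers into acylphloroglucinols by intramolecular Claisen condensation; new here is the α-carbon of a cyclic vinylogous ester as the nucleophile. Ring A closes in the 6-(enolexo)-exo-trig mode. No stereocentre is formed, and C2 is kept because about one equivalent of base is used, the methoxide set free is consumed by 13, and the cold mixture is acidified before a C3 enolate could expel O1. Chemoselectivity lies in the substrate: O1 is an ether, so the α-pyrone closure usual for such chains is shut off, C8 could reach C5 only through a four-membered ring and O4 only through an eight-membered one, and high dilution suppresses intermolecular acylation.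

Step 8
Reactants: 14 (2R)-2-[4-(benzyloxy)phenyl]-6-[2-(benzyloxy)benzyl]-5-hydroxy-7-methoxychroman-4-one
Product: 15 (+)-methylphelligrin A, (2R)-5-hydroxy-6-(2-hydroxybenzyl)-2-(4-hydroxyphenyl)-7-methoxychroman-4-one
Conditions: H2 (1 atm), 10% Pd/C, EtOAc, rt, stopped after two equivalents of H2
Reagents that add atoms: none
Why: Catalytic hydrogenolysis of the two aryl benzyl ethers in a neutral medium avoids the base-induced retro-oxa-Michael racemisation of 5-hydroxyflavanones, and stopping at two equivalents of hydrogen spares the slower-reacting benzylic C2–O1 bond and the chelated C4 ketone.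

Compound list
1 | 4-(benzyloxy)benzaldehyde | O=Cc1ccc(OCc2ccccc2)cc1 | starting material
2 | (E)-1-methoxy-3-(trimethylsilyloxy)buta-1,3-diene | CO/C=C/C(=C)O[Si](C)(C)C | starting material
3 | (1E,5R)-5-[4-(benzyloxy)phenyl]-1-methoxy-5-(trimethylsilyloxy)pent-1-en-3-one | CO/C=C/C(=O)C[C@@H](O[Si](C)(C)C)c1ccc(OCc2ccccc2)cc1 | intermediate
4 | (2R)-2-[4-(benzyloxy)phenyl]-2,3-dihydro-4H-pyran-4-one | C1=CC(=O)C[C@H](c2ccc(OCc3ccccc3)cc2)O1 | intermediate
5 | methyl acetoacetate | COC(=O)CC(C)=O | starting material
6 | 2-(benzyloxy)benzyl bromide | BrCc1ccccc1OCc1ccccc1 | starting material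
7 | methyl 2-[2-(benzyloxy)benzyl]-3-oxobutanoate (racemic) | COC(=O)C(Cc1ccccc1OCc1ccccc1)C(C)=O | intermediate
8 | methyl (E)-2-[2-(benzyloxy)benzyl]-3-methoxybut-2-enoate | COC(=O)/C(Cc1ccccc1OCc1ccccc1)=C(OC)\C | intermediate
9 | 2-[2-(benzyloxy)benzyl]-1,3-dimethoxy-1-(triethylsilyloxy)buta-1,3-diene (ketene acetal geometry undefined) | C=C(OC)C(Cc1ccccc1OCc1ccccc1)=C(OC)O[Si](CC)(CC)CC | intermediate
10 | methyl (E)-2-[2-(benzyloxy)benzyl]-4-{(2S,6R)-6-[4-(benzyloxy)phenyl]-4-(triethylsilyloxy)-5,6-dihydro-2H-pyran-2-yl}-3-methoxybut-2-enoate | COC(=O)/C(Cc1ccccc1OCc1ccccc1)=C(OC)\C[C@H]1C=C(O[Si](CC)(CC)CC)C[C@H](c2ccc(OCc3ccccc3)cc2)O1 | intermediate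
11 | methyl (E)-2-[2-(benzyloxy)benzyl]-4-{(2R)-2-[4-(benzyloxy)phenyl]-4-oxo-3,4-dihydro-2H-pyran-6-yl}-3-methoxybut-2-enoate | COC(=O)/C(Cc1ccccc1OCc1ccccc1)=C(OC)\CC1=CC(=O)C[C@H](c2ccc(OCc3ccccc3)cc2)O1 | intermediate
12 | lithium trienolate of 11 (C8-deprotonated, one resonance form drawn) | [Li+].COC(=O)C(Cc1ccccc1OCc1ccccc1)=C(OC)C=C1C=C([O-])C[C@H](c2ccc(OCc3ccccc3)cc2)O1 | intermediate
13 | (2R)-2-[4-(benzyloxy)phenyl]-6-[2-(benzyloxy)benzyl]-7-methoxy-2,3-dihydro-4H-chromene-4,5(4aH)-dione | COC1=C(Cc2ccccc2OCc2ccccc2)C(=O)C2C(=O)C[C@H](c3ccc(OCc4ccccc4)cc3)OC2=C1 | intermediate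
14 | (2R)-2-[4-(benzyloxy)phenyl]-6-[2-(benzyloxy)benzyl]-5-hydroxy-7-methoxychroman-4-one | COc1cc2c(c(O)c1Cc1ccccc1OCc1ccccc1)C(=O)C[C@H](c1ccc(OCc3ccccc3)cc1)O2 | intermediate
15 | (+)-methylphelligrin A | COc1cc2c(c(O)c1Cc1ccccc1O)C(=O)C[C@H](c1ccc(O)cc1)O2 | target

Total step count: 8. Longest linear sequence: 7 (steps 2 to 8).

Steps most likely to fail

Step 7. The fully delocalised anion may be too stabilised to acylate itself below the temperature at which proton exchange to C3 starts. That exchange would open ring C by β-elimination of O1 and erode the configuration at C2.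
- The fallback uses known chemistry, sets out from 6 and returns at 14. Ring A is taken from the aromatic pool and C2 is set last.
- Commercial 2',6'-dihydroxy-4'-methoxyacetophenone is condensed with N,N-dimethylformamide dimethyl acetal to the enaminone F1. Acid cyclises this to 5-hydroxy-7-methoxychromone F2, a single isomer because the ketone is symmetric.
- Iodination ortho to the chelated phenol with BnMe3N·ICl2 and CaCO3 gives the 6-iodochromone F3.
- Bromide 6 is converted with zinc dust and LiCl into 2-(benzyloxy)benzylzinc bromide F4. Negishi coupling of F3 with an excess of F4 under Pd(OAc)2 and SPhos gives the 6-benzylated chromone F5.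
- Enantioselective conjugate addition of 4-(benzyloxy)phenylboronic acid then delivers 14. The conditions are Pd(OCOCF3)2, 4-tert-butyl-2-(pyridin-2-yl)-4,5-dihydrooxazole (antipode chosen for 2R), NH4PF6 and water in 1,2-dichloroethane.

Step 5. Bond formation with the hindered, acid-labile diene may be slow, so that protodesilylation of 9 outruns γ-addition to the activated pyranone.
- The fallback sets out from 7 and 4 and returns at 11. The methyl enol ether is left out of the nucleophile and is installed last.
- Keto ester 7 is doubly silylated with Me3SiOTf and Et3N to the more nucleophilic 1,3-bis(trimethylsilyloxy)diene F6.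
- Pyranone 4 is pre-silylated with one equivalent of t-BuMe2SiOTf at −78 °C and F6 is added, giving the doubly silylated adduct F7.
- Aqueous work-up cleaves only the labile ester-conjugated trimethylsilyl enol ether and leaves the keto ester silyl enol ether F8.
- Pd(OAc)2 in MeCN oxidises F8 to the pyranone keto ester F9.
- Me3SiCHN2 in toluene–MeOH then O-methylates the strongly enolised C7 carbonyl to 11. It is accompanied by the C7=C8 double-bond isomer F10, which enters step 7 equally because it gives the same anion 12.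

Step 6. Protodesilylation to the saturated ketone may compete with β-hydride elimination. So may opening of ring C by β-alkoxide elimination from the palladium enolate.
- The fallback sets out from 10 and returns at 11. Dehydrogenation is replaced by selenoxide elimination.
- PhSeCl at −78 °C attacks the silyl enol ether regiospecifically at C4a to give the α-phenylselanyl ketone F11.
- H2O2 with pyridine at 0 °C gives the selenoxide F12, which undergoes syn-elimination toward the only β-hydrogen, C8a–H, to give 11.

Further compounds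
F1 | step 7 | (E)-1-(2,6-dihydroxy-4-methoxyphenyl)-3-(dimethylamino)prop-2-en-1-one | COc1cc(O)c(C(=O)/C=C/N(C)C)c(O)c1
F2 | step 7 | 5-hydroxy-7-methoxy-4H-chromen-4-one | COc1cc(O)c2c(c1)OC=CC2=O
F3 | step 7 | 5-hydroxy-6-iodo-7-methoxy-4H-chromen-4-one | COc1cc2OC=CC(=O)c2c(O)c1I
F4 | step 7 | 2-(benzyloxy)benzylzinc bromide | Br[Zn]Cc1ccccc1OCc1ccccc1
F5 | step 7 | 6-[2-(benzyloxy)benzyl]-5-hydroxy-7-methoxy-4H-chromen-4-one | COc1cc2OC=CC(=O)c2c(O)c1Cc1ccccc1OCc1ccccc1
F6 | step 5 | 2-[2-(benzyloxy)benzyl]-1-methoxy-1,3-bis(trimethylsilyloxy)buta-1,3-diene | C=C(O[Si](C)(C)C)C(Cc1ccccc1OCc1ccccc1)=C(OC)O[Si](C)(C)C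
F7 | step 5 | methyl 2-[2-(benzyloxy)benzyl]-4-{(2S,6R)-6-[4-(benzyloxy)phenyl]-4-(tert-butyldimethylsilyloxy)-5,6-dihydro-2H-pyran-2-yl}-3-(trimethylsilyloxy)but-2-enoate | COC(=O)C(Cc1ccccc1OCc1ccccc1)=C(O[Si](C)(C)C)C[C@H]1C=C(O[Si](C)(C)C(C)(C)C)C[C@H](c2ccc(OCc3ccccc3)cc2)O1
F8 | step 5 | methyl 2-[2-(benzyloxy)benzyl]-4-{(2S,6R)-6-[4-(benzyloxy)phenyl]-4-(tert-butyldimethylsilyloxy)-5,6-dihydro-2H-pyran-2-yl}-3-oxobutanoate | COC(=O)C(Cc1ccccc1OCc1ccccc1)C(=O)C[C@H]1C=C(O[Si](C)(C)C(C)(C)C)C[C@H](c2ccc(OCc3ccccc3)cc2)O1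
F9 | step 5 | methyl 2-[2-(benzyloxy)benzyl]-4-{(2R)-2-[4-(benzyloxy)phenyl]-4-oxo-3,4-dihydro-2H-pyran-6-yl}-3-oxobutanoate | COC(=O)C(Cc1ccccc1OCc1ccccc1)C(=O)CC1=CC(=O)C[C@H](c2ccc(OCc3ccccc3)cc2)O1
F10 | step 5 | methyl 2-[2-(benzyloxy)benzyl]-4-{(2R)-2-[4-(benzyloxy)phenyl]-4-oxo-3,4-dihydro-2H-pyran-6-yl}-3-methoxybut-3-enoate | COC(=O)C(Cc1ccccc1OCc1ccccc1)C(OC)=CC1=CC(=O)C[C@H](c2ccc(OCc3ccccc3)cc2)O1
F11 | step 6 | methyl (E)-2-[2-(benzyloxy)benzyl]-4-{(2S,6R)-6-[4-(benzyloxy)phenyl]-4-oxo-3-(phenylselanyl)tetrahydro-2H-pyran-2-yl}-3-methoxybut-2-enoate | COC(=O)/C(Cc1ccccc1OCc1ccccc1)=C(OC)\C[C@H]1C([Se]c2ccccc2)C(=O)C[C@H](c2ccc(OCc3ccccc3)cc2)O1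
F12 | step 6 | selenoxide of F11 | COC(=O)/C(Cc1ccccc1OCc1ccccc1)=C(OC)\C[C@H]1C([Se](=O)c2ccccc2)C(=O)C[C@H](c2ccc(OCc3ccccc3)cc2)O1
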